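**Plan**

- Retrosynthesis: the two phenol O–benzyl bonds are cut first, then the C5–H and C4–H bonds (hydrogenation of a C4=C5 enol acetate), then the acetyl–O bond at C5, then the four C–H bonds at C1, C2, C6 and C7, and last the C1–C2 and C6–C7 bonds (double aldol condensation of two O-benzylvanillin units with pentane-2,4-dione).
- Enabling feature: the C1–C7 chain carries the same 4-hydroxy-3-methoxyphenyl ring at both ends and oxygen on C3 and C5 either side of C4. The C3 ketone and the C5 acetate are therefore two oxidation levels of one symmetric heptane-3,5-dione, and C5 with its OAc and H is the enol acetate of that dione plus H2.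
- Forward: no ring is formed. The C7 chain is joined in one operation (C1–C2 and C6–C7), both alkenes are saturated, the symmetric dione is O-acetylated once (only one constitutional enol acetate is possible), the enol acetate is hydrogenated, and the benzyl ethers are removed.
- Stereochemistry: C5 is the only stereocentre. It is set as S by the chiral bisphosphine on rhodium, which adds hydrogen to the Re face of C5 of the Z-enol acetate. Nothing basic follows, so the beta-acetoxy ketone is neither eliminated nor racemised.

Key step: step 4

Assumption on the ligand: step 4 is written for the hand that gives the (S)-acetate; both antipodes are commercial, and the one that adds hydrogen to the Re face of C5 is fixed by a trial run with assignment of the product.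
Assumption on boron speciation: the boron chelates of step 1 are drawn as their dibutoxyboron forms; B–O–B-bridged forms of the same chelates are also present and hydrolyse to the same product.
Assumption on twofold operations: where one operation acts on both like chain ends (steps 1, 2 and 5, and the diketone reduction in the first fallback), the half-reacted species belong to the same reaction and are not numbered separately.

**Step 1**
Reactants: 1 4-(benzyloxy)-3-methoxybenzaldehyde (O-benzylvanillin; 2.1 equiv); 2 pentane-2,4-dione (acetylacetone)
Product: 5 O,O'-dibenzylcurcumin [(1E,6E)-1,7-bis(4-benzyloxy-3-methoxyphenyl)hepta-1,6-diene-3,5-dione], via acetylacetone dibutoxyboron chelate 3 (not isolated), via dibenzylcurcumin dibutoxyboron chelate 4 (not isolated)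
Conditions: 2, B2O3 (0.7 equiv), EtOAc, 80 °C; then 1, B(OnBu)3 (2 equiv), n-BuNH2 (0.3 equiv, slow addition), 80 °C; then 0.4 M aq. HCl, 60 °C
Reagents that add atoms: none
Why: Boron-templated double aldol condensation (the classical curcumin synthesis): the boron chelate blocks the central methylene of 2, so the amine-catalysed condensation with 1 and dehydration occur at both terminal methyl groups to give the E,E-dienedione chelate 4, which dilute acid hydrolyses to 5.

**Step 2**
Reactants: 5 O,O'-dibenzylcurcumin
Product: 6 1,7-bis(4-benzyloxy-3-methoxyphenyl)heptane-3,5-dione (O,O'-dibenzyltetrahydrocurcumin)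
Conditions: H2 (1 atm), 10% Pd/C, 2,2'-bipyridyl (0.5 equiv), THF/MeOH, rt
Reagents that add atoms: none
Why: Chemoselective heterogeneous hydrogenation: Pd/C poisoned by the chelating nitrogen base still saturates the two conjugated C=C bonds, is known to leave phenolic benzyl ethers intact, and should not reduce the enolised 1,3-dione at 1 atm.

**Step 3**
Reactants: 6 1,7-bis(4-benzyloxy-3-methoxyphenyl)heptane-3,5-dione; 7 acetyl chloride
Product: 8 (Z)-5-acetoxy-1,7-bis(4-benzyloxy-3-methoxyphenyl)hept-4-en-3-one (acetoxy group cis to the C3 carbonyl)
Conditions: AcCl (1.1 equiv), pyridine (1.5 equiv), CH2Cl2, −20 to 0 °C; rapid chromatography on neutral silica to remove any E isomer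
Reagents that add atoms: acetyl chloride (compound 7), CC(=O)Cl
Why: O-acylation of a 1,3-diketone to its enol ester: pyridine is too weak a base to open the hydrogen-bonded cis-enol of 6 to a free enolate, so acetyl transfer to oxygen should carry the U-shape into the Z vinylogous anhydride, the symmetry of 6 allows only one constitutional product, and leaving out DMAP or cyanide avoids the O-to-C acyl shift.

**Step 4**
Reactants: 8 (Z)-5-acetoxy-1,7-bis(4-benzyloxy-3-methoxyphenyl)hept-4-en-3-one
Product: 9 (S)-5-acetoxy-1,7-bis(4-benzyloxy-3-methoxyphenyl)heptan-3-one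
Conditions: [Rh(cod)(Me-DuPhos)]BF4 (2 mol %, as whichever enantiomer delivers 5S), H2 (10 bar), CH2Cl2, 25 °C
Reagents that add atoms: none
Why: Proposed new method: the cationic monovalent rhodium bisphosphine complex, freed from cyclooctadiene by hydrogen, should bind 8 as a five-membered chelate through the C4=C5 alkene and the acetate carbonyl oxygen, as an enamide binds; oxidative addition of H2, migratory insertion that puts rhodium on C5 and hydrogen on C4, and reductive elimination then add both hydrogens to one face and form the C4–H and C5–H bonds. The closest known reaction types are the Rh-bisphosphine asymmetric hydrogenation of enol acetates, of beta-acyloxy acrylates and of beta-keto enamides to beta-amido ketones; an acyclic beta-acetoxy enone with alkyl groups on both sides has not been shown. No ring is closed. C5, the only stereocentre, is controlled by the chiral ligand pocket, which with the chelate fixed should expose the Re face of C5 of the Z-alkene and so give S. The step needs facial selectivity, and chemoselectivity for C=C reduction over vinylic C–O cleavage, ketone reduction and benzyl ether hydrogenolysis. The single Z geometry and the two-point binding secure the first, and a mild homogeneous catalyst in non-nucleophilic CH2Cl2, which cannot solvolyse the vinylogous anhydride, secures the rest.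

**Step 5**
Reactants: 9 (S)-5-acetoxy-1,7-bis(4-benzyloxy-3-methoxyphenyl)heptan-3-one
Product: 10 (S)-5-acetoxy-1,7-bis(4-hydroxy-3-methoxyphenyl)heptan-3-one [(S)-5-O-acetylhexahydrocurcumin, the target]
Conditions: H2 (1 atm), 10% Pd/C, EtOAc, rt
Reagents that add atoms: none
Why: Hydrogenolysis of aryl benzyl ethers over unpoisoned Pd/C in neutral ethyl acetate frees both phenols, and with no acid or base present the E1cB-prone beta-acetoxy ketone should keep its acetate and its S configuration while the dialkyl ketone is untouched.

**Compound list**

1 | 4-(benzyloxy)-3-methoxybenzaldehyde (O-benzylvanillin) | COc1cc(C=O)ccc1OCc1ccccc1 | starting material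
2 | pentane-2,4-dione (acetylacetone) | CC(=O)CC(C)=O | starting material
3 | dibutoxyboron chelate of pentane-2,4-dione (2,2-dibutoxy-4,6-dimethyl-1,3,2-dioxaborinine) | CC1=CC(C)=[O+][B-](OCCCC)(OCCCC)O1 | intermediate
4 | dibutoxyboron chelate of O,O'-dibenzylcurcumin | COc1cc(/C=C/C2=CC(/C=C/c3ccc(OCc4ccccc4)c(OC)c3)=[O+][B-](OCCCC)(OCCCC)O2)ccc1OCc1ccccc1 | intermediate
5 | (1E,6E)-1,7-bis(4-benzyloxy-3-methoxyphenyl)hepta-1,6-diene-3,5-dione (O,O'-dibenzylcurcumin) | COc1cc(/C=C/C(=O)CC(=O)/C=C/c2ccc(OCc3ccccc3)c(OC)c2)ccc1OCc1ccccc1 | intermediate
6 | 1,7-bis(4-benzyloxy-3-methoxyphenyl)heptane-3,5-dione | COc1cc(CCC(=O)CC(=O)CCc2ccc(OCc3ccccc3)c(OC)c2)ccc1OCc1ccccc1 | intermediate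
7 | acetyl chloride | CC(=O)Cl | starting material
8 | (Z)-5-acetoxy-1,7-bis(4-benzyloxy-3-methoxyphenyl)hept-4-en-3-one | COc1cc(CC/C(OC(C)=O)=C/C(=O)CCc2ccc(OCc3ccccc3)c(OC)c2)ccc1OCc1ccccc1 | intermediate
9 | (S)-5-acetoxy-1,7-bis(4-benzyloxy-3-methoxyphenyl)heptan-3-one | COc1cc(CCC(=O)C[C@H](CCc2ccc(OCc3ccccc3)c(OC)c2)OC(C)=O)ccc1OCc1ccccc1 | intermediate
10 | (S)-5-acetoxy-1,7-bis(4-hydroxy-3-methoxyphenyl)heptan-3-one | COc1cc(CCC(=O)C[C@H](CCc2ccc(O)c(OC)c2)OC(C)=O)ccc1O | target

**Step count**

Total step count: 5. Longest linear sequence: 5 steps (1 and 2 to 5, then 6, 8, 9, 10).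

**Steps most likely to fail**

Step 4 (proposed method). Turnover may be slow because the electron-rich arenes or the ketone compete with the acetate for the cationic rhodium centre. Facial selectivity may be poor. The acetate may be lost by beta-acetoxy elimination if hydrogen goes to C5 first and rhodium to C4. The fallback uses known chemistry, sets out from dione 6 and comes back at 9. Noyori hydrogenation of the 1,3-diketone with [RuCl(p-cymene)((S)-BINAP)]Cl under H2 (50 bar) in MeOH/CH2Cl2 at 50 °C should reduce both carbonyls to the C2-symmetric anti-diol (3S,5S)-1,7-bis(4-benzyloxy-3-methoxyphenyl)heptane-3,5-diol F1. The BINAP hand is chosen by analogy with pentane-2,4-dione and confirmed by assignment. Trimethyl orthoacetate with catalytic PPTS in CH2Cl2 then closes the six-membered cyclic orthoester (4S,6S)-4,6-bis[2-(4-benzyloxy-3-methoxyphenyl)ethyl]-2-methoxy-2-methyl-1,3-dioxane F2. Aqueous acetic acid opens it without isolation to the monoacetate (3S,5S)-1,7-bis(4-benzyloxy-3-methoxyphenyl)-5-hydroxyheptan-3-yl acetate F3. The two hydroxyls of the diol are homotopic, so only one monoacetate can arise. Dess–Martin oxidation in CH2Cl2 converts the remaining carbinol to the ketone, erasing that centre and leaving C5 as S in 9.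

Step 3. Acylation may occur on carbon instead of oxygen, the double-bond geometry may be lost to the E isomer, or the vinylogous anhydride may hydrolyse during isolation. The fallback sets out from dione 6 and comes back at 8. It replaces irreversible acyl transfer under base by reversible acid-catalysed enol-ester exchange: 6 is heated in isopropenyl acetate with catalytic p-TsOH while acetone distils off. E and Z then equilibrate through the protonated enol ester towards the Z isomer, in which the small acetoxy group rather than the alkyl chain sits cis to the acyl group, and without base no O-to-C shift can start. No compound outside the route is made (F0).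

Step 2. The aryl benzyl ethers may be lost by hydrogenolysis, or the enolised dione carbonyl may be over-reduced. The fallback sets out from aldehyde 1 (with 2) and comes back at 6, building the saturated chain by alkylation so that no alkene has to be hydrogenated. NaBH4 in MeOH reduces 1 to [4-(benzyloxy)-3-methoxyphenyl]methanol F4. PBr3 in Et2O at 0 °C gives 1-(benzyloxy)-4-(bromomethyl)-2-methoxybenzene F5. The dianion of 2 (LDA, 2.1 equiv, THF, 0 °C) is alkylated at its terminal carbon by the bromide to give 6-(4-benzyloxy-3-methoxyphenyl)hexane-2,4-dione F6. A second dianion formation at the remaining methyl group and alkylation with the same bromide gives 6.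

**Further compounds**

F1 | step 4 | (3S,5S)-1,7-bis(4-benzyloxy-3-methoxyphenyl)heptane-3,5-diol | COc1cc(CC[C@H](O)C[C@H](CCc2ccc(OCc3ccccc3)c(OC)c2)O)ccc1OCc1ccccc1
F2 | step 4 | (4S,6S)-4,6-bis[2-(4-benzyloxy-3-methoxyphenyl)ethyl]-2-methoxy-2-methyl-1,3-dioxane | COc1cc(CC[C@H]2C[C@H](CCc3ccc(OCc4ccccc4)c(OC)c3)OC(C)(OC)O2)ccc1OCc1ccccc1
F3 | step 4 | (3S,5S)-1,7-bis(4-benzyloxy-3-methoxyphenyl)-5-hydroxyheptan-3-yl acetate | COc1cc(CC[C@H](O)C[C@H](CCc2ccc(OCc3ccccc3)c(OC)c2)OC(C)=O)ccc1OCc1ccccc1
F0 | step 3 | none | none
F4 | step 2 | [4-(benzyloxy)-3-methoxyphenyl]methanol | COc1cc(CO)ccc1OCc1ccccc1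
F5 | step 2 | 1-(benzyloxy)-4-(bromomethyl)-2-methoxybenzene | COc1cc(CBr)ccc1OCc1ccccc1
F6 | step 2 | 6-(4-benzyloxy-3-methoxyphenyl)hexane-2,4-dione | CC(=O)CC(=O)CCc1ccc(OCc2ccccc2)c(OC)c1
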